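**Strategy.** The route rests on cutting the pyran ring (ring C) of the flavan at C4–C4a and O1–C2, which leaves a resorcinol (ring A) and a three-carbon 1-arylallyl unit carrying ring B. In one operation a confined chiral Brønsted acid joins racemic 1-(5-hydroxy-2-methoxyphenyl)prop-2-en-1-ol to 4-bromoresorcinol. Friedel–Crafts allylation occurs at the ring A carbon para to one hydroxyl and ortho to the other (future C4a). Enantioselective hydroalkoxylation follows at the benzylic carbon (C2), which the ortho-methoxy group of ring B turns into a stabilised cation. Both alcohol enantiomers converge on the (2S)-6-bromoflavan-7-ol. The bromine at C6 later becomes a boronic acid for a rhodium-catalysed asymmetric conjugate addition that sets the diarylmethine.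

Key step: step 2

Remark: compounds 1, 3, 8 and 9 are taken as commercial, and since the sense of induction of the chiral acid in step 2 cannot be predicted with confidence, the catalyst enantiomer that leads to (2S) is to be fixed by a first screen of both antipodes.

Step 1
Reactants: 1 5-hydroxy-2-methoxybenzaldehyde
Product: 2 rac-1-(5-hydroxy-2-methoxyphenyl)prop-2-en-1-ol
Conditions: vinylmagnesium bromide (2.3 equiv), THF, −78 → 0 °C; aq. NH4Cl
Reagents that add atoms: vinylmagnesium bromide, C=C[Mg]Br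
Why: Grignard 1,2-addition to the aldehyde after the first equivalent has deprotonated the phenol; the carbinol is formed racemic on purpose because step 2 erases this stereocenter.

Step 2
Reactants: 2 rac-1-(5-hydroxy-2-methoxyphenyl)prop-2-en-1-ol; 3 4-bromobenzene-1,3-diol
Product: 5 (2S)-6-bromo-2-(5-hydroxy-2-methoxyphenyl)-3,4-dihydro-2H-chromen-7-ol, via (E)-cinnamylresorcinol 4 (not isolated)
Conditions: imidodiphosphorimidate (IDPi) Brønsted acid with 3,3'-aryl BINOL walls and N-triflyl core (5 mol %; the antipode that gives the (2S)-flavan), 3 (1.5 equiv), 5 Å MS, CHCl3, −20 → 25 °C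
Reagents that add atoms: none
Why: Proposed new method: the acid ionises racemic 2 to an (E)-1-arylallyl cation paired with the chiral anion, ring A attacks its CH2 terminus through the carbon para to one hydroxyl and ortho to the other (Friedel–Crafts allylation, C4–C4a), and the same acid then protonates the styrene of 4 at C3 so that the neighbouring phenol oxygen captures the benzylic C2 cation, which the ortho-methoxy group of ring B stabilises (O1–C2). The closest known reaction types are the achiral-acid-catalysed one-pot flavan synthesis from phenols and cinnamyl alcohols, itself modelled on the biogenetic cinnamylation of phenols, and the asymmetric intramolecular hydroalkoxylation of alkenols by confined IDPi acids. The pyran ring closes in a 6-endo-trig Markovnikov hydroalkoxylation. C2 is set under catalyst control by the confined counteranion, which leaves one face of the benzylic cation open to the phenol, and because the carbinol stereocenter of 2 is destroyed on ionisation both enantiomers and any cinnamyl isomer converge on the same product. The step needs attack at resorcinol C6 and not at the carbon between the two hydroxyls, linear and not branched allylation, and 6-endo and not 5-exo closure; the crowded position between the hydroxyls, conjugation of the linear styrene and the benzylic cation secure these in turn, and the much lower nucleophilicity of the monophenol ring of 2 keeps it from competing with 3.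

Step 3
Reactants: 5 (2S)-6-bromo-2-(5-hydroxy-2-methoxyphenyl)-3,4-dihydro-2H-chromen-7-ol
Product: 6 (2S)-7-(benzyloxy)-2-[5-(benzyloxy)-2-methoxyphenyl]-6-bromo-3,4-dihydro-2H-chromene
Conditions: BnBr (2.4 equiv), K2CO3, DMF, 50 °C
Reagents that add atoms: benzyl bromide, BrCc1ccccc1
Why: Williamson ether synthesis masks both phenols so that step 4 can use an organolithium; the aryl bromide and C2 are not touched by carbonate base.

Step 4
Reactants: 6 (2S)-7-(benzyloxy)-2-[5-(benzyloxy)-2-methoxyphenyl]-6-bromo-3,4-dihydro-2H-chromene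
Product: 7 [(2S)-7-(benzyloxy)-2-[5-(benzyloxy)-2-methoxyphenyl]-3,4-dihydro-2H-chromen-6-yl]boronic acid
Conditions: n-BuLi (1.1 equiv), THF, −78 °C; B(OiPr)3, −78 °C → rt; 1 M HCl
Reagents that add atoms: triisopropyl borate, CC(C)OB(OC(C)C)OC(C)C; water, O
Why: Lithium–bromine exchange followed by borate trapping (borylation of an aryllithium) should outpace any attack on the benzyl ethers at −78 °C, and mild hydrolysis frees the boronic acid.

Step 5
Reactants: 8 1-(4-hydroxy-2-methoxyphenyl)ethan-1-one; 9 4-(benzyloxy)benzaldehyde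
Product: 10 (E)-3-[4-(benzyloxy)phenyl]-1-(4-hydroxy-2-methoxyphenyl)prop-2-en-1-one
Conditions: KOH (50% aq.), EtOH, rt; then dilute HCl
Reagents that add atoms: none
Why: Claisen–Schmidt aldol condensation with a non-enolisable aldehyde; E1cB dehydration should give the (E)-enone, the phenoxide only slowing enolate formation.

Step 6
Reactants: 7 [(2S)-7-(benzyloxy)-2-[5-(benzyloxy)-2-methoxyphenyl]-3,4-dihydro-2H-chromen-6-yl]boronic acid; 10 (E)-3-[4-(benzyloxy)phenyl]-1-(4-hydroxy-2-methoxyphenyl)prop-2-en-1-one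
Product: 11 (3R)-3-[4-(benzyloxy)phenyl]-3-[(2S)-7-(benzyloxy)-2-[5-(benzyloxy)-2-methoxyphenyl]-3,4-dihydro-2H-chromen-6-yl]-1-(4-hydroxy-2-methoxyphenyl)propan-1-one
Conditions: [Rh(OH)((R)-BINAP)]2 (3 mol %), 10 (1.5 equiv), dioxane/H2O 10:1, 50 °C
Reagents that add atoms: none
Why: Hayashi–Miyaura rhodium-catalysed asymmetric 1,4-addition, in which the aryl–rhodium/(R)-BINAP species should add to the α-re face of the (E)-enone (catalyst control by the established binap quadrant model, independent of the remote C2) and so set the (R)-diarylmethine, the base-free hydroxo complex leaving the phenol of 10 protonated.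

Step 7
Reactants: 11 (3R)-3-[4-(benzyloxy)phenyl]-3-[(2S)-7-(benzyloxy)-2-[5-(benzyloxy)-2-methoxyphenyl]-3,4-dihydro-2H-chromen-6-yl]-1-(4-hydroxy-2-methoxyphenyl)propan-1-one
Product: 12 4-methylbenzenesulfonylhydrazone of ketone 11 (C=N geometry undefined)
Conditions: TsNHNH2 (1.5 equiv), cat. AcOH, EtOH, 70 °C
Reagents that add atoms: 4-methylbenzenesulfonohydrazide, Cc1ccc(cc1)S(=O)(=O)NN
Why: Acid-catalysed condensation of the aryl ketone with the sulfonyl hydrazide (tosylhydrazone formation) runs under conditions too mild to ionise the flavan C2–O1 bond.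

Step 8
Reactants: 12 4-methylbenzenesulfonylhydrazone of ketone 11
Product: 13 4-[(3R)-3-[4-(benzyloxy)phenyl]-3-[(2S)-7-(benzyloxy)-2-[5-(benzyloxy)-2-methoxyphenyl]-3,4-dihydro-2H-chromen-6-yl]propyl]-3-methoxyphenol
Conditions: catecholborane (3 equiv), CHCl3, 0 °C → rt; NaOAc·3H2O, reflux
Reagents that add atoms: none
Why: Kabalka-type tosylhydrazone reduction, in which hydride adds to C=N, acetate triggers loss of sulfinate and the diazene loses N2, so the carbonyl carbon becomes CH2 without a cation that could open the flavan or epimerise the methine.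

Step 9
Reactants: 13 4-[(3R)-3-[4-(benzyloxy)phenyl]-3-[(2S)-7-(benzyloxy)-2-[5-(benzyloxy)-2-methoxyphenyl]-3,4-dihydro-2H-chromen-6-yl]propyl]-3-methoxyphenol
Product: 14 (2S)-6-[(1R)-3-(4-hydroxy-2-methoxyphenyl)-1-(4-hydroxyphenyl)propyl]-2-(5-hydroxy-2-methoxyphenyl)-3,4-dihydro-2H-chromen-7-ol
Conditions: H2 (1 atm), 10% Pd/C, EtOAc/MeOH, rt
Reagents that add atoms: none
Why: Hydrogenolysis of the three benzyl ethers over palladium on carbon under neutral conditions should be faster than cleavage of the cyclic benzylic C2–O1 bond and leaves both methyl ethers and both stereocenters intact.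

**Compound list**

1 | 5-hydroxy-2-methoxybenzaldehyde | COc1ccc(O)cc1C=O | starting material
2 | rac-1-(5-hydroxy-2-methoxyphenyl)prop-2-en-1-ol | COc1ccc(O)cc1C(O)C=C | intermediate
3 | 4-bromobenzene-1,3-diol | Oc1ccc(Br)c(O)c1 | starting material
4 | (E)-4-bromo-6-[3-(5-hydroxy-2-methoxyphenyl)prop-2-en-1-yl]benzene-1,3-diol | COc1ccc(O)cc1/C=C/Cc1cc(Br)c(O)cc1O | intermediate
5 | (2S)-6-bromo-2-(5-hydroxy-2-methoxyphenyl)-3,4-dihydro-2H-chromen-7-ol | Brc1cc2c(cc1O)O[C@H](c1cc(O)ccc1OC)CC2 | intermediate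
6 | (2S)-7-(benzyloxy)-2-[5-(benzyloxy)-2-methoxyphenyl]-6-bromo-3,4-dihydro-2H-chromene | Brc1cc2c(cc1OCc1ccccc1)O[C@H](c1cc(OCc3ccccc3)ccc1OC)CC2 | intermediate
7 | [(2S)-7-(benzyloxy)-2-[5-(benzyloxy)-2-methoxyphenyl]-3,4-dihydro-2H-chromen-6-yl]boronic acid | OB(O)c1cc2c(cc1OCc1ccccc1)O[C@H](c1cc(OCc3ccccc3)ccc1OC)CC2 | intermediate
8 | 1-(4-hydroxy-2-methoxyphenyl)ethan-1-one | CC(=O)c1ccc(O)cc1OC | starting material
9 | 4-(benzyloxy)benzaldehyde | O=Cc1ccc(OCc2ccccc2)cc1 | starting material
10 | (E)-3-[4-(benzyloxy)phenyl]-1-(4-hydroxy-2-methoxyphenyl)prop-2-en-1-one | COc1cc(O)ccc1C(=O)/C=C/c1ccc(OCc2ccccc2)cc1 | intermediate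
11 | (3R)-3-[4-(benzyloxy)phenyl]-3-[(2S)-7-(benzyloxy)-2-[5-(benzyloxy)-2-methoxyphenyl]-3,4-dihydro-2H-chromen-6-yl]-1-(4-hydroxy-2-methoxyphenyl)propan-1-one | COc1cc(O)ccc1C(=O)C[C@H](c1ccc(OCc2ccccc2)cc1)c1cc2c(cc1OCc1ccccc1)O[C@H](c1cc(OCc3ccccc3)ccc1OC)CC2 | intermediate
12 | N'-[(3R)-3-[4-(benzyloxy)phenyl]-3-[(2S)-7-(benzyloxy)-2-[5-(benzyloxy)-2-methoxyphenyl]-3,4-dihydro-2H-chromen-6-yl]-1-(4-hydroxy-2-methoxyphenyl)propylidene]-4-methylbenzenesulfonohydrazide (C=N geometry undefined) | COc1cc(O)ccc1C(=NNS(=O)(=O)c1ccc(C)cc1)C[C@H](c1ccc(OCc2ccccc2)cc1)c1cc2c(cc1OCc1ccccc1)O[C@H](c1cc(OCc3ccccc3)ccc1OC)CC2 | intermediate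
13 | 4-[(3R)-3-[4-(benzyloxy)phenyl]-3-[(2S)-7-(benzyloxy)-2-[5-(benzyloxy)-2-methoxyphenyl]-3,4-dihydro-2H-chromen-6-yl]propyl]-3-methoxyphenol | COc1cc(O)ccc1CC[C@H](c1ccc(OCc2ccccc2)cc1)c1cc2c(cc1OCc1ccccc1)O[C@H](c1cc(OCc3ccccc3)ccc1OC)CC2 | intermediate
14 | (2S)-6-[(1R)-3-(4-hydroxy-2-methoxyphenyl)-1-(4-hydroxyphenyl)propyl]-2-(5-hydroxy-2-methoxyphenyl)-3,4-dihydro-2H-chromen-7-ol | COc1cc(O)ccc1CC[C@H](c1ccc(O)cc1)c1cc2c(cc1O)O[C@H](c1cc(O)ccc1OC)CC2 | target

**Step count and risks**

Total step count: 9. Longest linear sequence: 8 steps (steps 1, 2, 3, 4, 6, 7, 8, 9, from compound 1).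

Steps most likely to fail:

Step 2. Enantiocontrol may be lost because the benzylic cation escapes the chiral ion pair, or because the product reopens at C2–O1 under the acid and racemises; the electron-rich product may also be allylated a second time. The fallback uses known chemistry, sets out from 3 and 2 and comes back at 5. Iodination of 3 with N-iodosuccinimide in MeCN should give 4-bromo-6-iodobenzene-1,3-diol F1. A Jeffery–Heck reaction of F1 with 2 (Pd(OAc)2, Bu4NCl, NaHCO3, DMF, 50 °C), in which the palladium hydride walks to the carbinol carbon, should give 3-(5-bromo-2,4-dihydroxyphenyl)-1-(5-hydroxy-2-methoxyphenyl)propan-1-one F2. Noyori transfer hydrogenation (RuCl[(R,R)-TsDPEN](p-cymene), HCO2H/Et3N) should give 4-bromo-6-[(3R)-3-hydroxy-3-(5-hydroxy-2-methoxyphenyl)propyl]benzene-1,3-diol F3. Mitsunobu cyclisation (PPh3, DIAD, THF, 0 °C) then closes O1–C2 with inversion to 5.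

Step 6. Protodeboronation of the ortho-alkoxy arylboronic acid may outrun its insertion into the electron-rich enone, so that the valuable fragment is lost as the arene. The fallback exchanges the roles of the partners, sets out from 6 and comes back at 11. Lithium–bromine exchange on 6 (n-BuLi, THF, −78 °C) and quenching with DMF should give (2S)-7-(benzyloxy)-2-[5-(benzyloxy)-2-methoxyphenyl]-3,4-dihydro-2H-chromene-6-carbaldehyde F4. Claisen–Schmidt condensation of F4 with 8 (KOH, EtOH) should give (E)-3-[(2S)-7-(benzyloxy)-2-[5-(benzyloxy)-2-methoxyphenyl]-3,4-dihydro-2H-chromen-6-yl]-1-(4-hydroxy-2-methoxyphenyl)prop-2-en-1-one F5. Addition of commercial 4-(benzyloxy)phenylboronic acid in excess with [Rh(OH)((S)-BINAP)]2 then gives 11; the ligand antipode changes because the migrating aryl and the β-aryl have exchanged roles.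

Step 8. Hydride delivery to the hindered, electron-rich hydrazone may stay incomplete, or elimination to an alkene may compete during the acetate stage. The fallback replaces the diazene pathway by an ionic one, sets out from 11 and comes back at 13. Reduction of 11 with NaBH4 (MeOH/THF) should give (3R)-3-[4-(benzyloxy)phenyl]-3-[(2S)-7-(benzyloxy)-2-[5-(benzyloxy)-2-methoxyphenyl]-3,4-dihydro-2H-chromen-6-yl]-1-(4-hydroxy-2-methoxyphenyl)propan-1-ol F6 as a mixture of carbinol epimers. Ionic hydrogenation (Et3SiH, TFA, CH2Cl2, −40 °C) through the cation stabilised by the para-hydroxyl and ortho-methoxy groups then gives 13, the low temperature keeping the less easily ionised C2–O1 bond closed.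

Further compounds
F1 | step 2 | 4-bromo-6-iodobenzene-1,3-diol | Oc1cc(O)c(I)cc1Br
F2 | step 2 | 3-(5-bromo-2,4-dihydroxyphenyl)-1-(5-hydroxy-2-methoxyphenyl)propan-1-one | COc1ccc(O)cc1C(=O)CCc1cc(Br)c(O)cc1O
F3 | step 2 | 4-bromo-6-[(3R)-3-hydroxy-3-(5-hydroxy-2-methoxyphenyl)propyl]benzene-1,3-diol | COc1ccc(O)cc1[C@H](O)CCc1cc(Br)c(O)cc1O
F4 | step 6 | (2S)-7-(benzyloxy)-2-[5-(benzyloxy)-2-methoxyphenyl]-3,4-dihydro-2H-chromene-6-carbaldehyde | O=Cc1cc2c(cc1OCc1ccccc1)O[C@H](c1cc(OCc3ccccc3)ccc1OC)CC2
F5 | step 6 | (E)-3-[(2S)-7-(benzyloxy)-2-[5-(benzyloxy)-2-methoxyphenyl]-3,4-dihydro-2H-chromen-6-yl]-1-(4-hydroxy-2-methoxyphenyl)prop-2-en-1-one | COc1cc(O)ccc1C(=O)/C=C/c1cc2c(cc1OCc1ccccc1)O[C@H](c1cc(OCc3ccccc3)ccc1OC)CC2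
F6 | step 8 | (3R)-3-[4-(benzyloxy)phenyl]-3-[(2S)-7-(benzyloxy)-2-[5-(benzyloxy)-2-methoxyphenyl]-3,4-dihydro-2H-chromen-6-yl]-1-(4-hydroxy-2-methoxyphenyl)propan-1-ol (epimers at C1) | COc1cc(O)ccc1C(O)C[C@H](c1ccc(OCc2ccccc2)cc1)c1cc2c(cc1OCc1ccccc1)O[C@H](c1cc(OCc3ccccc3)ccc1OC)CC2
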